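Rings: A = terminal 2,6-dihydroxyphenyl, B = inner catechol (chain on C1, ring C on C2, OH on C4 and C5), C = inner resorcinol (acyl on C1, OH on C2 and C6, ring B on C3), D = terminal catechol.
Retrosynthesis cuts, in this order: the four catechol O-CH3 bonds (protection), the C(=O)-CH2 bond at ring C, the biaryl bond between rings B and C, the C(=O)-CH2 bond at ring A, and the two aryl-CH2 bonds of rings B and D.
Enabling feature: on ring C, as on ring A, the acyl carbon sits on C1 between the phenolic oxygens on C2 and C6. The matching aldehyde is therefore a salicylaldehyde. Its phenoxide O and formyl C hold rhodium in a five-membered chelate, and the formyl C-H bond adds across a terminal vinyl group to give the ketone at its final oxidation level with the resorcinol OH groups free.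
Forward: one octenyl borane serves both chains, giving alkene 4 (ring D) and bromo alkene 6 (ring B). Then 6 + aldehyde 7 gives ring A ketone 8, borylation and biaryl coupling with 9 give aldehyde 11, 11 + 4 give the full skeleton 12, and demethylation gives 13. All four arenes are bought and no ring is built.
Stereochemistry: the target has no stereocentre, and the biaryl axis carries only one ortho substituent on each ring, so it rotates freely and nothing has to be controlled.

Key step: step 8

Remark: compounds 1, 3 and 7 and the reagents 9-BBN, NIS, NBS and B2pin2 are taken as commercial.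

Step 1
Reactants: 1 octa-1,7-diene
Product: 2 9-(oct-7-en-1-yl)-9-borabicyclo[3.3.1]nonane
Conditions: 9-BBN (0.5 M in THF), 1 (4 equiv), THF, 0 °C to rt; excess 1 removed in vacuo, 2 kept as a THF stock solution
Reagents that add atoms: 9-BBN (9-borabicyclo[3.3.1]nonane), B1C2CCCC1CCC2
Why: Brown hydroboration with 9-BBN places boron on the terminal carbon with high anti-Markovnikov selectivity, and the large excess of the symmetrical diene keeps the second vinyl group untouched.

Step 2
Reactants: 2 9-(oct-7-en-1-yl)-9-borabicyclo[3.3.1]nonane; 3 4-bromo-1,2-dimethoxybenzene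
Product: 4 1,2-dimethoxy-4-(oct-7-en-1-yl)benzene
Conditions: Pd(dppf)Cl2 (cat.), 3 M aq NaOH, THF, 65 °C
Reagents that add atoms: none
Why: In this B-alkyl Suzuki-Miyaura coupling the hydroxide-activated primary alkyl borane transmetalates to the arylpalladium bromide faster than the distant vinyl group can enter a Heck pathway, and dppf holds back beta-hydride elimination.

Step 3
Reactants: 3 4-bromo-1,2-dimethoxybenzene
Product: 5 1-bromo-2-iodo-4,5-dimethoxybenzene
Conditions: NIS, TFA (cat.), MeCN, rt
Reagents that add atoms: N-iodosuccinimide, O=C1CCC(=O)N1I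
Why: Electrophilic aromatic iodination with acid-activated NIS should go to the only free position para to a methoxy group, which is the carbon next to bromine, as is usual for 4-haloveratroles.

Step 4
Reactants: 2 9-(oct-7-en-1-yl)-9-borabicyclo[3.3.1]nonane; 5 1-bromo-2-iodo-4,5-dimethoxybenzene
Product: 6 1-bromo-4,5-dimethoxy-2-(oct-7-en-1-yl)benzene
Conditions: Pd(dppf)Cl2 (cat.), Cs2CO3, DMF/THF/H2O, rt
Reagents that add atoms: none
Why: This B-alkyl Suzuki-Miyaura coupling is chemoselective because zerovalent palladium inserts much faster into the carbon-iodine bond than into the carbon-bromine bond at room temperature, and the new ortho chain shields the remaining bromide further.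

Step 5
Reactants: 6 1-bromo-4,5-dimethoxy-2-(oct-7-en-1-yl)benzene; 7 2,6-dihydroxybenzaldehyde
Product: 8 9-(2-bromo-4,5-dimethoxyphenyl)-1-(2,6-dihydroxyphenyl)nonan-1-one
Conditions: [Rh(cod)(OMe)]2 (cat.), dcpm (bis(dicyclohexylphosphino)methane), MonoPhos (BINOL-derived phosphoramidite), MeCN, 80 °C, argon
Reagents that add atoms: none
Why: In this phenoxide-directed rhodium-catalysed intermolecular hydroacylation of an unactivated terminal alkene with a salicylaldehyde, the O,C-chelated acyl rhodium hydride resists decarbonylation, the small-bite-angle diphosphine favours the linear ketone, and monovalent rhodium leaves the aryl bromide alone.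

Step 6
Reactants: 7 2,6-dihydroxybenzaldehyde
Product: 9 3-bromo-2,6-dihydroxybenzaldehyde
Conditions: NBS (1.0 equiv), MeCN, -10 to 0 °C
Reagents that add atoms: N-bromosuccinimide, O=C1CCC(=O)N1Br
Why: In this electrophilic bromination of a phenol, C3 and C5 of the symmetrical aldehyde are equivalent and each is ortho to one hydroxyl and para to the other, so one equivalent of NBS in the cold should give a single monobromide.

Step 7
Reactants: 8 9-(2-bromo-4,5-dimethoxyphenyl)-1-(2,6-dihydroxyphenyl)nonan-1-one; 9 3-bromo-2,6-dihydroxybenzaldehyde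
Product: 11 3-[2-[9-(2,6-dihydroxyphenyl)-9-oxononyl]-4,5-dimethoxyphenyl]-2,6-dihydroxybenzaldehyde, via pinacol boronate 10 (not isolated)
Conditions: 8, B2pin2 (1.1 equiv), KOAc, Pd2(dba)3 (cat.), XPhos, 1,4-dioxane, 100 °C; then 9, aq K3PO4, 80 °C, same pot
Reagents that add atoms: bis(pinacolato)diboron, CC1(C)OB(OC1(C)C)B1OC(C)(C)C(C)(C)O1 (its boryl group stands in 10 only)
Why: One-pot Miyaura borylation and Suzuki-Miyaura biaryl coupling both tolerate free phenols, ketones and aldehydes, and the bulky electron-rich phosphine drives oxidative addition into the two electron-rich bromides and closes the doubly ortho-substituted biaryl bond.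

Step 8
Reactants: 11 3-[2-[9-(2,6-dihydroxyphenyl)-9-oxononyl]-4,5-dimethoxyphenyl]-2,6-dihydroxybenzaldehyde; 4 1,2-dimethoxy-4-(oct-7-en-1-yl)benzene
Product: 12 1-[3-[2-[9-(2,6-dihydroxyphenyl)-9-oxononyl]-4,5-dimethoxyphenyl]-2,6-dihydroxyphenyl]-9-(3,4-dimethoxyphenyl)nonan-1-one
Conditions: 4 (2 equiv), [Rh(cod)(OMe)]2 (cat.), dcpm, MonoPhos, MeCN/1,4-dioxane, 80 °C, argon
Reagents that add atoms: none
Why: Protonolysis of the Rh-OMe bond by a ring C phenol gives a phenoxide of monovalent rhodium that inserts into the neighbouring formyl C-H bond to form a five-membered O,C-chelated acyl hydride of trivalent rhodium, after which alkene 4 binds, the hydride moves to its inner carbon and reductive elimination joins the acyl carbon to the terminal CH2. The closest known reaction type is the phenoxide-directed rhodium-catalysed intermolecular hydroacylation of unactivated terminal alkenes with salicylaldehydes, which also covers doubly ortho-substituted and polyhydroxylated aldehydes. No ring is closed and no stereocentre is created. Linear over branched selectivity is needed and should come from the small bite angle of dcpm, under which branched insertion is reversible while linear insertion leads on to product. Decarbonylation has to be outrun, which the rigid chelate (no free cis site for CO extrusion) and the pi-acidic phosphoramidite (faster reductive elimination) should secure. Site selectivity is inherent because 11 holds a single formyl C-H bond, its ring A ketone, methyl ethers and biaryl are inert, and the excess of 4 makes up for any chain-walking isomerisation.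

Step 9
Reactants: 12 1-[3-[2-[9-(2,6-dihydroxyphenyl)-9-oxononyl]-4,5-dimethoxyphenyl]-2,6-dihydroxyphenyl]-9-(3,4-dimethoxyphenyl)nonan-1-one
Product: 13 giganteone A
Conditions: BBr3 (excess), CH2Cl2, -78 °C to rt; ice-water quench, work-up under argon
Reagents that add atoms: none
Why: Standard aryl methyl ether cleavage with BBr3 removes the four catechol methyl groups, while the two ketones are only held as boron chelates that hydrolyse on work-up.

Compound list
1 | octa-1,7-diene | C=CCCCCC=C | starting material
2 | 9-(oct-7-en-1-yl)-9-borabicyclo[3.3.1]nonane | C=CCCCCCCB1C2CCCC1CCC2 | intermediate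
3 | 4-bromo-1,2-dimethoxybenzene (4-bromoveratrole) | COc1ccc(Br)cc1OC | starting material
4 | 1,2-dimethoxy-4-(oct-7-en-1-yl)benzene | C=CCCCCCCc1ccc(OC)c(OC)c1 | intermediate
5 | 1-bromo-2-iodo-4,5-dimethoxybenzene | COc1cc(Br)c(I)cc1OC | intermediate
6 | 1-bromo-4,5-dimethoxy-2-(oct-7-en-1-yl)benzene | C=CCCCCCCc1cc(OC)c(OC)cc1Br | intermediate
7 | 2,6-dihydroxybenzaldehyde | O=Cc1c(O)cccc1O | starting material
8 | 9-(2-bromo-4,5-dimethoxyphenyl)-1-(2,6-dihydroxyphenyl)nonan-1-one | O=C(CCCCCCCCc1cc(OC)c(OC)cc1Br)c1c(O)cccc1O | intermediate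
9 | 3-bromo-2,6-dihydroxybenzaldehyde | O=Cc1c(O)ccc(Br)c1O | intermediate
10 | 1-(2,6-dihydroxyphenyl)-9-[4,5-dimethoxy-2-(4,4,5,5-tetramethyl-1,3,2-dioxaborolan-2-yl)phenyl]nonan-1-one | O=C(CCCCCCCCc1cc(OC)c(OC)cc1B1OC(C)(C)C(C)(C)O1)c1c(O)cccc1O | intermediate
11 | 3-[2-[9-(2,6-dihydroxyphenyl)-9-oxononyl]-4,5-dimethoxyphenyl]-2,6-dihydroxybenzaldehyde | O=C(CCCCCCCCc1cc(OC)c(OC)cc1-c1ccc(O)c(C=O)c1O)c1c(O)cccc1O | intermediate
12 | 1-[3-[2-[9-(2,6-dihydroxyphenyl)-9-oxononyl]-4,5-dimethoxyphenyl]-2,6-dihydroxyphenyl]-9-(3,4-dimethoxyphenyl)nonan-1-one (giganteone A with both catechols as dimethyl ethers) | O=C(CCCCCCCCc1cc(OC)c(OC)cc1-c1ccc(O)c(C(=O)CCCCCCCCc2ccc(OC)c(OC)c2)c1O)c1c(O)cccc1O | intermediate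
13 | giganteone A | O=C(CCCCCCCCc1cc(O)c(O)cc1-c1ccc(O)c(C(=O)CCCCCCCCc2ccc(O)c(O)c2)c1O)c1c(O)cccc1O | target

Total step count: 9
Longest linear sequence: 6 steps (3, 4, 5, 7, 8, 9; the path 1, 4, 5, 7, 8, 9 is equally long)

Steps most likely to fail

Step 8. Three processes may outrun C-C bond formation: decarbonylation of the crowded acyl rhodium hydride, trapping of rhodium by the keto-diphenol unit of ring A, and chain walking of the alkene. The fallback replaces C-H activation by polar addition and oxidation. It sets out from 11 and 4 and comes back at 13. All four phenols of 11 are methylated (MeI, K2CO3, DMF) to give the hexamethoxy keto aldehyde F1. Alkene 4 is hydrobrominated under radical anti-Markovnikov conditions (HBr, dibenzoyl peroxide, hexane, 0 °C) to 4-(8-bromooctyl)-1,2-dimethoxybenzene F2, which with Mg in THF gives the alkylmagnesium bromide F3. At -78 °C this reagent should add to the formyl group of the aldehyde in preference to the twisted, doubly ortho-substituted ketone and give the racemic secondary alcohol F4. Dess-Martin oxidation removes that stereocentre again and gives the octamethyl ether diketone F5, and BBr3 in CH2Cl2 cleaves all eight methyl ethers to 13.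

Step 7. Oxidative addition into the phenoxide form of 9 may be sluggish, and 10 may undergo protodeboronation while it waits. Either bromide may also be reduced. The fallback masks the coupling partner and runs the sequence stepwise. It sets out from 9 and 8 and comes back at 11. Compound 9 is converted with MOMCl and i-Pr2NEt in CH2Cl2 into 3-bromo-2,6-bis(methoxymethoxy)benzaldehyde F6. Boronate 10 is made from 8 as before but is isolated. The two are joined by Suzuki-Miyaura coupling (Pd(OAc)2, SPhos, K3PO4, toluene/H2O, 80 °C) to give the bis-MOM biaryl aldehyde F7. Treatment with 2 M aq HCl in THF at 50 °C takes off both acetals without touching the methyl ethers and gives 11.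

Step 5. Decarbonylation of 7 and isomerisation of 6 to unreactive internal olefins may consume both partners. The fallback forms the aryl-C(=O) bond in place of the C(=O)-CH2 bond. It sets out from 6 and comes back at 8. Linear-selective hydroformylation of 6 (Rh(acac)(CO)2, Xantphos, CO/H2, toluene, 80 °C) gives 9-(2-bromo-4,5-dimethoxyphenyl)nonanal F8. Commercial 1,3-bis(methoxymethoxy)benzene is lithiated between its two oxygens (n-BuLi, THF, 0 °C) to 2,6-bis(methoxymethoxy)phenyllithium F9. This adds to the aldehyde at -78 °C faster than it exchanges with the aryl bromide and gives the racemic benzylic alcohol F10. Dess-Martin oxidation gives the bis-MOM ketone F11, and 2 M aq HCl in THF releases 8.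

Further compounds
F1 | step 8 | 3-[2-[9-(2,6-dimethoxyphenyl)-9-oxononyl]-4,5-dimethoxyphenyl]-2,6-dimethoxybenzaldehyde | O=C(CCCCCCCCc1cc(OC)c(OC)cc1-c1ccc(OC)c(C=O)c1OC)c1c(OC)cccc1OC
F2 | step 8 | 4-(8-bromooctyl)-1,2-dimethoxybenzene | BrCCCCCCCCc1ccc(OC)c(OC)c1
F3 | step 8 | 8-(3,4-dimethoxyphenyl)octylmagnesium bromide | Br[Mg]CCCCCCCCc1ccc(OC)c(OC)c1
F4 | step 8 | racemic 9-[2-[3-[9-(3,4-dimethoxyphenyl)-1-hydroxynonyl]-2,4-dimethoxyphenyl]-4,5-dimethoxyphenyl]-1-(2,6-dimethoxyphenyl)nonan-1-one | O=C(CCCCCCCCc1cc(OC)c(OC)cc1-c1ccc(OC)c(C(O)CCCCCCCCc2ccc(OC)c(OC)c2)c1OC)c1c(OC)cccc1OC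
F5 | step 8 | giganteone A octamethyl ether | O=C(CCCCCCCCc1cc(OC)c(OC)cc1-c1ccc(OC)c(C(=O)CCCCCCCCc2ccc(OC)c(OC)c2)c1OC)c1c(OC)cccc1OC
F6 | step 7 | 3-bromo-2,6-bis(methoxymethoxy)benzaldehyde | O=Cc1c(OCOC)ccc(Br)c1OCOC
F7 | step 7 | 3-[2-[9-(2,6-dihydroxyphenyl)-9-oxononyl]-4,5-dimethoxyphenyl]-2,6-bis(methoxymethoxy)benzaldehyde | O=C(CCCCCCCCc1cc(OC)c(OC)cc1-c1ccc(OCOC)c(C=O)c1OCOC)c1c(O)cccc1O
F8 | step 5 | 9-(2-bromo-4,5-dimethoxyphenyl)nonanal | O=CCCCCCCCCc1cc(OC)c(OC)cc1Br
F9 | step 5 | 2,6-bis(methoxymethoxy)phenyllithium | [Li]c1c(OCOC)cccc1OCOC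
F10 | step 5 | racemic 9-(2-bromo-4,5-dimethoxyphenyl)-1-[2,6-bis(methoxymethoxy)phenyl]nonan-1-ol | OC(CCCCCCCCc1cc(OC)c(OC)cc1Br)c1c(OCOC)cccc1OCOC
F11 | step 5 | 9-(2-bromo-4,5-dimethoxyphenyl)-1-[2,6-bis(methoxymethoxy)phenyl]nonan-1-one | O=C(CCCCCCCCc1cc(OC)c(OC)cc1Br)c1c(OCOC)cccc1OCOC
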